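(The numbers in the tables come from a simulation on assumed constants.)

Complex with three exchanged could not pass 40.0% of the charge in north, since each one takes 3 incoming ligand and north got 1.20 equiv. That ceiling did not stop the earlier runs: blue's works out at 46.7%, yet blue levelled at 11.3%, a quarter of it.

in all of them: starting complex 0.50 M

| charge | incoming ligand | leaving ligand | remark | time |
|---|---|---|---|---|
| blue | 1.4 equiv | 2 equiv | run made earlier |  |
| amber | 2.2 equiv | 2 equiv | run made earlier |  |
| teal | 3.7 equiv | 2 equiv | run made earlier |  |
| north | 1.20 equiv | 2.00 equiv |  | 2.5 min |
| west | 1.50 equiv | 2.00 equiv |  | 2.5 min |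
| north-east | 4.00 equiv | 2.00 equiv |  | 2.5 min |

| run | time / s | complex with three exchanged / % |
|---|---|---|
| blue | 10.0 | 1.3 |
| blue | 25.0 | 5.4 |
| blue | 50.0 | 9.0 |
| blue | 80.0 | 11.3 |
| blue | 120 | 11.4 |
| amber | 10.0 | 3.8 |
| amber | 25.0 | 11.3 |
| amber | 50.0 | 16.6 |
| amber | 80.0 | 17.0 |
| amber | 120 | 17.8 |
| teal | 10.0 | 10.0 |
| teal | 25.0 | 21.0 |
| teal | 50.0 | 27.5 |
| teal | 80.0 | 28.4 |
| teal | 120 | 27.5 |

(each reading ± 0.5 percentage points)



- complex with three exchanged at the end, in percent of the starting complex charged, for each flask in turn (north, west, north-east)

I turned the question round: what would the readings show if three independent exchanges at equilibrium set the yield? At low conversion, with free ligand near its charge, the plateau would then go with the cube of the charge, a factor of 18.5 from blue to teal; that cube can't be carried so far, since the whole charge stands 8.85 times above blue's plateau, so teal could reach at most that factor. Teal stood 2.46 times above it, on a charge 2.64 times larger. So I carried a plainer rule, the yield per equivalent: the mean of the last two readings divided by the equivalents of incoming ligand charged. Blue gave 8.11% per equivalent and teal 7.55%. I took each new flask from its nearest run: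

north: 8.11% × 1.20 equiv = 9.73%

west: 8.11% × 1.50 equiv = 12.2%

north-east: 7.55% × 4.00 equiv = 30.2%

North-east lay past teal, so I went round once more, continuing the fall in yield per equivalent from blue to teal:

north-east, second round: 29.9%

The forecast gave 9.8%, 12.2% and 30%, close to mine: “The plateau is almost proportional to the incoming ligand”.

The flasks gave 9.92%, 12.6% and 28.0%.

    complex with one exchanged + incoming ligand ⇌ leaving ligand + complex with two exchanged (K = 17.5, k = 0.0518 /M/s)
    leaving ligand → by-product carried off (k = 0.00178 /s)
    complex with two exchanged + incoming ligand ⇌ leaving ligand + complex with three exchanged (K = 16.0, k = 0.256 /M/s)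
    2 incoming ligand → self-condensation product (k = 0.0243 /M/s)
    starting complex + incoming ligand ⇌ leaving ligand + complex with one exchanged (K = 3.60, k = 0.0980 /M/s)

North gave 8.27% per equivalent against blue's 8.11%, while north-east gave 7.00%, lower than teal's 7.55%. In north, of their turnover up to the asked time, the first exchange had done half by 0.0676 min and the self-condensation 56% by 0.250 min, both much earlier than the 2.5 min asked. By that time, [incoming ligand] in north was down to 11% of its charge.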